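**Retrosynthetic overview**
1. Feature: in the ten-membered ring C1–C10, the atoms C10=C1–C2–C3–C4=C5 form a 1,5-diene once the C1/C10 oxirane is read back as its E-alkene. The Cope isomer of this diene is the cyclohexane C5–C6–C7–C8–C9–C10, which carries vinyl (C1=C2) and C14 on C10, and OH plus the acrylate (C3=C4–C15) on C5.
2. Target ⇒ (C9 acetate, C14 (R)-2-methylbutanoate, Sharpless oxirane) ⇒ diene ester ⇒ (Z-enol triflate, Pd/formate) ⇒ ten-membered β-keto ester ⇒ anionic oxy-Cope ⇒ trans-1,2-dialkenylcyclohexanol.
3. The acrylate is delivered to C5 from a tether on the axial C14–OH, through a temporary cis-fused lactone. An external nucleophile would enter anti to axial C14 and give the C5 epimer, which rearranges to the Z-C1=C10 alkene.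
4. Quaternary C10 comes from a semipinacol vinyl shift C5→C10 in a spiro-epoxy alcohol made from (S)-carvone. C7 comes from the chiral pool, C9 from a Luche reduction, and C14 is the carvone methyl group, oxidised through two epoxide steps.
5. Ring order: cyclohexane (carvone) → temporary δ-lactone (step 10, opened in step 11) → ten-membered carbocycle (step 13) → oxirane (step 17).

Key step: step 13

Remark on numbering: ring atoms are C1 (oxirane CH), C2, C3, C4 (C–CO2Me, ester carbon C15), C5, C6, C7 (isopropenyl), C8, C9, C10 (bears C14). "Upper face" is the face of ring C5–C10 that carries the isopropenyl group.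
Assumption: compounds 1, 8, 11 and 25 are taken as purchasable, 25 as the single (R)-enantiomer.

Step 1
Reactants: 1 (S)-(+)-carvone
Product: 2 (+)-cis-carveol (1S,5S; C9–OH cis to isopropenyl)
Conditions: NaBH4, CeCl3·7H2O, MeOH, 0 °C
Reagents that add atoms: none
Why: Luche reduction; 1,2-hydride delivery along the axial path, trans to the equatorial isopropenyl group, should give the pseudo-equatorial alcohol and so set C9 cis to C7.

Step 2
Reactants: 2 (+)-cis-carveol
Product: 3 all-cis C5,C10-epoxy alcohol (oxirane O, C9–OH and isopropenyl on the upper face)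
Conditions: VO(acac)2 (2 mol %), t-BuOOH, toluene, 0 °C → rt
Reagents that add atoms: tert-butyl hydroperoxide, CC(C)(C)OO
Why: Hydroxyl-directed vanadium-catalysed epoxidation; the vanadate ester of C9–OH delivers oxygen to its own face and only to the allylic C5=C10 alkene, so the isopropenyl group is left alone.

Step 3
Reactants: 3 all-cis epoxy alcohol
Product: 4 C9 TBS ether of 3
Conditions: TBSCl, imidazole, DMF, rt
Reagents that add atoms: tert-butyldimethylsilyl chloride, CC(C)(C)[Si](C)(C)Cl
Why: Standard silylation; it permanently distinguishes the C9 oxygen from the C5 oxygen, without which the 2-methylene-1,3-diol array of the next step would be meso.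

Step 4
Reactants: 4 epoxy silyl ether
Product: 5 exocyclic allylic alcohol (C10=C14H2; C5–OH, C9–OTBS and isopropenyl all cis and equatorial)
Conditions: TMP, n-BuLi, then Et2AlCl, toluene, 0 °C; add 4, 0 °C; cold 1 M HCl work-up
Reagents that add atoms: none
Why: Base-induced isomerisation of an epoxide to an allylic alcohol by syn β-elimination; aluminium binds the oxirane oxygen and the hindered amide takes a proton from C14, the only group on C10 with a hydrogen syn to that oxygen, so C10–O breaks and the C5–O configuration is kept.

Step 5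
Reactants: 5 exocyclic allylic alcohol
Product: 6 spiro-epoxy alcohol (C10–O axial on the upper face, C14H2 equatorial)
Conditions: VO(acac)2 (2 mol %), t-BuOOH, toluene, 0 °C
Reagents that add atoms: tert-butyl hydroperoxide, CC(C)(C)OO
Why: Hydroxyl-directed vanadium epoxidation of the 1,1-disubstituted allylic alkene; the equatorial C5–O bond leans toward the upper face of C10=C14 and ring flattening can open the O–C5–C10=C14 torsion only on that side, so oxygen should enter axially while the isopropenyl group stays untouched.

Step 6
Reactants: 6 spiro-epoxy alcohol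
Product: 7 spiro-epoxy ketone (C5=O)
Conditions: Dess–Martin periodinane, pyridine, CH2Cl2, 0 °C → rt
Reagents that add atoms: none
Why: Dess–Martin oxidation of the secondary alcohol under buffered conditions that leave the oxirane, silyl ether and alkenes alone.

Step 7
Reactants: 7 spiro-epoxy ketone; 8 vinylmagnesium bromide
Product: 9 tertiary epoxy alcohol (vinyl axial on the lower face, C5–OH equatorial)
Conditions: THF, −78 °C; aq. NH4Cl
Reagents that add atoms: vinylmagnesium bromide, C=C[Mg]Br
Why: Grignard 1,2-addition; the small sp2 nucleophile takes the axial path on the lower face, anti to the axial C10–O bond, which puts vinyl antiperiplanar to that bond (C5 is only a relay centre here).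

Step 8
Reactants: 9 tertiary epoxy alcohol
Product: 10 2-(hydroxymethyl)-2-vinyl ketone (C5=O; on C10 vinyl equatorial and down, C14H2OH axial and up)
Conditions: ZnBr2 (20 mol %), CH2Cl2, 0 °C → rt
Reagents that add atoms: none
Why: Semipinacol rearrangement of a 2,3-epoxy alcohol; the Lewis acid opens the oxirane at tertiary C10 while the antiperiplanar vinyl group shifts from C5 to the lower face of C10 with inversion, which sets the quaternary centre and returns the C5 ketone.

Step 9
Reactants: 10 hydroxymethyl vinyl ketone; 11 2,3-dibromopropanoyl chloride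
Product: 13 2-bromoacrylate ester of 10, via 2,3-dibromopropanoate ester 12 (not isolated)
Conditions: Et3N (2.5 equiv), CH2Cl2, −20 → 0 °C
Reagents that add atoms: 2,3-dibromopropanoyl chloride, O=C(Cl)C(Br)CBr
Why: O-acylation followed by E2 loss of HBr, the usual entry to 2-bromoacrylates; C10 carries no hydrogen, so the β-acyloxy ketone cannot eliminate.

Step 10
Reactants: 13 2-bromoacrylate ester
Product: 14 cis-fused α-methylene-β-hydroxy-δ-lactone (C4 equatorial and up on C5, C5–OH axial and down)
Conditions: CrCl2 (6 equiv), NiCl2 (2 mol %), DMF, rt, high dilution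
Reagents that add atoms: none
Why: Proposed new method: Ni(0) should insert into the electron-poor C4–Br bond and pass the alkenyl group to Cr(III); the resulting α-chromio acrylate (a chromium allenolate) is non-basic, so the enolisable C5 ketone is not deprotonated, and it adds to C5=O in a six-membered closure that, from the axial C14 tether, can reach only the upper face, which sets C5 with C4 cis to C14 and the OH axial (a trans-fused lactone is geometrically out of reach); the closest known reaction types are the Nozaki–Hiyama–Kishi alkenylation of aldehydes, including its ring-closing form, and the chromium(II) Reformatsky reaction.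

Step 11
Reactants: 14 hydroxy lactone
Product: 16 hydroxy methyl ester (C14–OH free), via potassium carboxylate 15 (not isolated)
Conditions: KOH (1.0 equiv), THF–H2O, 0 °C; evaporate cold; MeI, DMF, 0 °C; used crude
Reagents that add atoms: potassium hydroxide, [K+].[OH-]; iodomethane, CI
Why: Saponification of the lactone and SN2 methylation of the carboxylate salt; no methoxide is present that could add to the acrylate and no acid that would close the lactone again.

Step 12
Reactants: 16 hydroxy methyl ester
Product: 17 trans-1,2-dialkenylcyclohexanol (C5: OH axial, acrylate equatorial; C10: vinyl equatorial, C14H2OTES axial; C9–OTBS and isopropenyl equatorial)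
Conditions: TESOTf (1.05 equiv), 2,6-lutidine, CH2Cl2, −78 °C
Reagents that add atoms: triethylsilyl triflate, CC[Si](CC)(CC)OS(=O)(=O)C(F)(F)F
Why: Silylation with the triflate at low temperature is far faster at the primary than at the tertiary alcohol and caps C14–OH before it can re-lactonise.

Step 13
Reactants: 17 trans-1,2-dialkenylcyclohexanol
Product: 20 ten-membered β-keto ester drawn as its chelated enol (E-C1=C10), via potassium alkoxide 18 (not isolated), via potassium enolate 19 (not isolated)
Conditions: KHMDS (1.1 equiv), 18-crown-6 (1.2 equiv), THF (0.005 M), −78 → 0 °C; AcOH, −78 °C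
Reagents that add atoms: none
Why: Deprotonation gives alkoxide 18, whose C5–O⁻ weakens the C5–C10 bond and drives a concerted, strongly polarised [3,3] shift in which C2 bonds to the acrylate terminus C3; this is the anionic oxy-Cope rearrangement of a 1,2-dialkenylcyclohexanol, the known route to cyclodec-5-enones. The ten-membered ring is not closed end to end but released from the six-membered ring by forming C2–C3 and breaking C5–C10, a four-atom ring expansion through a chair-like six-centre array. No stereocentre is made (C5 and C10 become sp2, C7 and C9 are untouched); what is set is the C1=C10 geometry, because about the C5–C10 axis C4 lies between C1 and C14, so C2 can meet C3 only on the C14 side and C9 ends trans to C2 (E). With the trans-dialkenyl relationship this result does not depend on chair versus boat, which only affects the enolate geometry that is erased later, and the reacting conformer is the ground-state chair with isopropenyl, OTBS and both alkenyl groups equatorial. The ester makes the product the stabilised enolate 19, so the shift is irreversible and should run cold, which together with high dilution and a non-nucleophilic base holds back oxa-Michael oligomerisation of the acrylate.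

Step 14
Reactants: 20 β-keto ester
Product: 21 (Z)-enol triflate (OTf cis to CO2Me; C3 and C6 cis on the ring)
Conditions: LiOTf, Et3N, Tf2O, CH2Cl2, −78 → 0 °C
Reagents that add atoms: triflic anhydride, O=S(=O)(C(F)(F)F)OS(=O)(=O)C(F)(F)F
Why: O-sulfonylation of the lithium-chelated enolate; Li+ held between the C5 oxygen and the ester carbonyl keeps them cis, so the Z-enol triflate should form at the only doubly activated position, C4.

Step 15
Reactants: 21 (Z)-enol triflate
Product: 22 diene ester (C4=C5 with H cis to CO2Me, E by CIP; E-C1=C10)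
Conditions: Pd(OAc)2 (5 mol %), PPh3 (10 mol %), HCO2H, Et3N, DMF, 40 °C
Reagents that add atoms: none
Why: Palladium-catalysed formate reduction of an enol triflate (oxidative addition, decarboxylation of formate, reductive elimination) proceeds with retention, so H replaces OTf and gives the C4=C5 geometry of the target, and no allylic ester is yet present for Pd(0) to ionise.

Step 16
Reactants: 22 diene ester
Product: 23 C14 allylic alcohol (C9–OTBS kept)
Conditions: PPTS (10 mol %), MeOH–CH2Cl2, 0 °C
Reagents that add atoms: none
Why: Acid-catalysed methanolysis distinguishes the primary triethylsilyl ether from the hindered secondary TBS ether.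

Step 17
Reactants: 23 C14 allylic alcohol
Product: 24 (1R,10S)-epoxy alcohol (trans oxirane)
Conditions: Ti(OiPr)4 (0.2 equiv), L-(+)-DIPT (0.24 equiv), t-BuOOH, 4 Å MS, CH2Cl2, −20 °C
Reagents that add atoms: tert-butyl hydroperoxide, CC(C)(C)OO
Why: Sharpless asymmetric epoxidation; only the alkene allylic to the free C14–OH reacts, syn addition to the E-alkene gives the trans oxirane, and the L-(+)-tartrate, which gives (2S)-type epoxy alcohols, maps here onto oxygen delivery that makes C10 S and C1 R.

Step 18
Reactants: 24 epoxy alcohol; 25 (R)-2-methylbutanoic acid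
Product: 26 C14 (R)-2-methylbutanoate
Conditions: DIC, DMAP (10 mol %), CH2Cl2, 0 °C → rt
Reagents that add atoms: (R)-2-methylbutanoic acid, CC[C@@H](C)C(=O)O
Why: Steglich esterification of the primary alcohol under mild conditions that should not enolise the α-stereocentre of the acid, which is carried in from 25.

Step 19
Reactants: 26 silyl-protected epoxy diester
Product: 27 C9 alcohol
Conditions: HF·pyridine, pyridine, THF, 0 °C → rt
Reagents that add atoms: none
Why: Fluoride desilylation in a buffered, non-basic medium; no alkoxide forms, so Payne rearrangement, acyl shift and transannular oxa-Michael addition to C5 are avoided.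

Step 20
Reactants: 27 C9 alcohol
Product: 28 target CNP0352790.1
Conditions: Ac2O, pyridine, DMAP (cat.), CH2Cl2, 0 °C
Reagents that add atoms: acetic anhydride, CC(=O)OC(C)=O
Why: Acetylation with retention at C9; placing the acetate last means no intermediate has a secondary acetate next to a free primary C14–OH (1,3-acyl shift), and no allylic acetate meets Pd(0) or Ti(IV).

**Compound list**
1 | (S)-(+)-carvone | C=C(C)[C@H]1CC=C(C)C(=O)C1 | starting material
2 | (+)-cis-carveol, (1S,5S) | C=C(C)[C@H]1CC=C(C)[C@@H](O)C1 | intermediate
3 | all-cis epoxy alcohol: 1-methyl-4-isopropenyl-7-oxabicyclo[4.1.0]heptan-2-ol, with O, OH and isopropenyl on one face | C=C(C)[C@H]1C[C@H]2O[C@@]2(C)[C@@H](O)C1 | intermediate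
4 | TBS ether of 3 | C=C(C)[C@H]1C[C@H]2O[C@@]2(C)[C@@H](O[Si](C)(C)C(C)(C)C)C1 | intermediate
5 | all-cis 3-(TBSO)-2-methylidene-5-isopropenylcyclohexan-1-ol | C=C(C)[C@H]1C[C@@H](O)C(=C)[C@@H](O[Si](C)(C)C(C)(C)C)C1 | intermediate
6 | spiro-epoxy alcohol (1-oxaspiro[2.5]octan-4-ol, oxirane O axial and cis to C5–OH) | C=C(C)[C@H]1C[C@@H](O)[C@]2(CO2)[C@@H](O[Si](C)(C)C(C)(C)C)C1 | intermediate
7 | spiro-epoxy ketone | C=C(C)[C@H]1CC(=O)[C@]2(CO2)[C@@H](O[Si](C)(C)C(C)(C)C)C1 | intermediate
8 | vinylmagnesium bromide | C=C[Mg]Br | starting material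
9 | tertiary epoxy alcohol (vinyl trans to oxirane O) | C=C(C)[C@H]1C[C@](O)(C=C)[C@]2(CO2)[C@@H](O[Si](C)(C)C(C)(C)C)C1 | intermediate
10 | 3-(TBSO)-2-(hydroxymethyl)-5-isopropenyl-2-vinylcyclohexanone (CH2OH cis to OTBS and isopropenyl) | C=C(C)[C@H]1CC(=O)[C@@](C=C)(CO)[C@@H](O[Si](C)(C)C(C)(C)C)C1 | intermediate
11 | 2,3-dibromopropanoyl chloride | O=C(Cl)C(Br)CBr | starting material
12 | 2,3-dibromopropanoate of 10 (CHBr epimers) | C=C(C)[C@H]1CC(=O)[C@@](C=C)(COC(=O)C(Br)CBr)[C@@H](O[Si](C)(C)C(C)(C)C)C1 | intermediate
13 | 2-bromoacrylate of 10 | C=C(C)[C@H]1CC(=O)[C@@](C=C)(COC(=O)C(Br)=C)[C@@H](O[Si](C)(C)C(C)(C)C)C1 | intermediate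
14 | cis-fused lactone: 4a-hydroxy-4-methylidene-8a-vinyl-8-(TBSO)-6-isopropenyl-hexahydroisochroman-3-one | C=C(C)[C@H]1C[C@@]2(O)C(=C)C(=O)OC[C@@]2(C=C)[C@@H](O[Si](C)(C)C(C)(C)C)C1 | intermediate
15 | potassium carboxylate from 14 | C=C(C)[C@H]1C[C@@](O)(C(=C)C(=O)[O-])[C@@](C=C)(CO)[C@@H](O[Si](C)(C)C(C)(C)C)C1.[K+] | intermediate
16 | hydroxy methyl ester | C=C(C)[C@H]1C[C@@](O)(C(=C)C(=O)OC)[C@@](C=C)(CO)[C@@H](O[Si](C)(C)C(C)(C)C)C1 | intermediate
17 | trans-1,2-dialkenylcyclohexanol (key-step precursor, C14–OTES) | C=C(C)[C@H]1C[C@@](O)(C(=C)C(=O)OC)[C@@](C=C)(CO[Si](CC)(CC)CC)[C@@H](O[Si](C)(C)C(C)(C)C)C1 | intermediate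
18 | potassium alkoxide of 17 | C=C(C)[C@H]1C[C@@]([O-])(C(=C)C(=O)OC)[C@@](C=C)(CO[Si](CC)(CC)CC)[C@@H](O[Si](C)(C)C(C)(C)C)C1.[K+] | intermediate
19 | ten-membered potassium enolate (geometry as delivered by the chair) | C=C(C)[C@H]1C/C([O-])=C(C(=O)OC)/CC/C=C(CO[Si](CC)(CC)CC)/[C@@H](O[Si](C)(C)C(C)(C)C)C1.[K+] | intermediate
20 | ten-membered β-keto ester, chelated enol (key-step product) | C=C(C)[C@H]1C/C(O)=C(/C(=O)OC)CC/C=C(CO[Si](CC)(CC)CC)/[C@@H](O[Si](C)(C)C(C)(C)C)C1 | intermediate
21 | (Z)-enol triflate | C=C(C)[C@H]1C/C(OS(=O)(=O)C(F)(F)F)=C(/C(=O)OC)CC/C=C(CO[Si](CC)(CC)CC)/[C@@H](O[Si](C)(C)C(C)(C)C)C1 | intermediate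
22 | (1(10)E,4E)-diene ester | C=C(C)[C@H]1C/C=C(/C(=O)OC)CC/C=C(CO[Si](CC)(CC)CC)/[C@@H](O[Si](C)(C)C(C)(C)C)C1 | intermediate
23 | C14 allylic alcohol | C=C(C)[C@H]1C/C=C(/C(=O)OC)CC/C=C(CO)/[C@@H](O[Si](C)(C)C(C)(C)C)C1 | intermediate
24 | (1R,10S)-epoxy alcohol | C=C(C)[C@H]1C/C=C(/C(=O)OC)CC[C@H]2O[C@]2(CO)[C@@H](O[Si](C)(C)C(C)(C)C)C1 | intermediate
25 | (R)-2-methylbutanoic acid | CC[C@@H](C)C(=O)O | starting material
26 | C14 (R)-2-methylbutanoate, C9–OTBS | C=C(C)[C@H]1C/C=C(/C(=O)OC)CC[C@H]2O[C@]2(COC(=O)[C@H](C)CC)[C@@H](O[Si](C)(C)C(C)(C)C)C1 | intermediate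
27 | C9 alcohol | C=C(C)[C@H]1C/C=C(/C(=O)OC)CC[C@H]2O[C@]2(COC(=O)[C@H](C)CC)[C@@H](O)C1 | intermediate
28 | methyl (1R,4E,7S,9S,10S)-9-acetoxy-1,10-epoxy-7-isopropenyl-14-[(2R)-2-methylbutanoyloxy]cyclodec-4-ene-4-carboxylate (numbering as above) | C=C(C)[C@H]1C/C=C(/C(=O)OC)CC[C@H]2O[C@]2(COC(=O)[C@H](C)CC)[C@@H](OC(C)=O)C1 | target

Total step count: 20. Longest linear sequence: 20 (from 1).

**Steps most likely to fail**

1. Step 10 (labelled step). The alkenyl-metal species may be protonated or dimerise before it adds to the hindered ketone. The fallback uses known chemistry, sets out from 10 and returns at 14. Acylation with bromoacetyl bromide and pyridine gives the bromoacetate F1. SmI2 (2.2 equiv, THF, −78 °C) effects the intramolecular samarium Reformatsky reaction of this β-(bromoacetoxy) ketone to give the cis-fused β-hydroxy-δ-lactone F2, with the same tether-enforced C5 configuration. Double deprotonation with LDA and Eschenmoser's salt gives the Mannich base F3. N-methylation with MeI and elimination with NaHCO3 installs the methylene group and gives 14.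

2. Step 13. The naked alkoxide may add to the acrylate of a second molecule, or the C5–C10 bond may break heterolytically and the allyl anion be protonated before C2–C3 forms. The fallback removes the anion, sets out from 17 and returns at 20. TMSOTf and 2,6-lutidine give the tertiary trimethylsilyl ether F4. Heating in o-dichlorobenzene with BHT (about 170 °C) runs the neutral siloxy-Cope shift through the same diequatorial chair to the ten-membered silyl enol ether F5, a push–pull alkene that holds the equilibrium on the ring-expanded side. Aqueous citric acid in MeOH releases 20.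

3. Step 17. Turnover may be slow because C2 is cis to the CH2OH group, and facial selectivity may be poor if the exposed face of the ring alkene opposes the tartrate. The fallback gives up the directing alcohol, sets out from 23 and returns at 26. Steglich esterification with 25 is done first and gives the allylic ester F6. Shi epoxidation (fructose-derived ketone or its enantiomer, whichever matches the 1R,10S face, with Oxone and K2CO3 buffer in MeCN–DMM–H2O at 0 °C) then oxidises the trisubstituted E-alkene in preference to the 1,1-disubstituted isopropenyl group and the electron-poor enoate.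

**Further compounds**
F1 | step 10 | bromoacetate of 10 | C=C(C)[C@H]1CC(=O)[C@@](C=C)(COC(=O)CBr)[C@@H](O[Si](C)(C)C(C)(C)C)C1
F2 | step 10 | cis-fused β-hydroxy-δ-lactone (C4H2) | C=C(C)[C@H]1C[C@@]2(O)CC(=O)OC[C@@]2(C=C)[C@@H](O[Si](C)(C)C(C)(C)C)C1
F3 | step 10 | α-(dimethylaminomethyl) lactone (C4 epimers) | C=C(C)[C@H]1C[C@@]2(O)C(CN(C)C)C(=O)OC[C@@]2(C=C)[C@@H](O[Si](C)(C)C(C)(C)C)C1
F4 | step 13 | C5 trimethylsilyl ether of 17 | C=C(C)[C@H]1C[C@@](O[Si](C)(C)C)(C(=C)C(=O)OC)[C@@](C=C)(CO[Si](CC)(CC)CC)[C@@H](O[Si](C)(C)C(C)(C)C)C1
F5 | step 13 | ten-membered trimethylsilyl enol ether | C=C(C)[C@H]1C/C(O[Si](C)(C)C)=C(C(=O)OC)/CC/C=C(CO[Si](CC)(CC)CC)/[C@@H](O[Si](C)(C)C(C)(C)C)C1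
F6 | step 17 | C14 (R)-2-methylbutanoate of 23 | C=C(C)[C@H]1C/C=C(/C(=O)OC)CC/C=C(COC(=O)[C@H](C)CC)/[C@@H](O[Si](C)(C)C(C)(C)C)C1
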